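**Plan**

- Retrosynthesis: remove the silyl group on O4′, take the formyl group back to a C3 methyl ester, and cut the C5–prenyl bond (aromatic Claisen from O4).
- The furan O1–C2 bond is then opened to a ring-A phenol plus an aryl ketone, i.e. a 3-aroylbenzofuran-2(3H)-one. Its C1′–C2 and C2–C3 bonds are cut together to give an aryl bromide, carbon monoxide and a phloroglucinol-derived lactone.
- Enabling feature: furan C2 is bonded only to O1, C3 and aryl C1′, so it is a ketone-level carbon that CO can deliver. C3 and the formyl carbon map onto the acidic α-carbon and the carbonyl of a benzofuran-2(3H)-one fused to ring A.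
- Forward: the ring-A lactone is made first; the three-component carbonylation attaches ring B through the new carbonyl carbon without closing a ring; acid then exchanges the lactone ring for the furan ring.
- 6-O-Methylation, C5 prenylation through the 4-O-(1,1-dimethylallyl) ether, ester-to-aldehyde adjustment and desilylation complete the target.
- Stereochemistry: the target has no stereocentre and no stereogenic alkene. The transient stereocentres (C3 of the acylated lactone, C5 of a Claisen dienone) are racemic and are erased by aromatisation.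

Key step: step 4

Remark on the chemistry: ebenfuran IV is achiral, so "single enantiomer" is taken to mean the single constitution shown, and no enantioselective step is required.

**Route**

Step 1
Reactants: 1 (2,4,6-trimethoxyphenyl)acetic acid
Product: 3 4,6-dihydroxybenzofuran-2(3H)-one, via (2,4,6-trihydroxyphenyl)acetic acid 2 (not isolated)
Conditions: BBr3 (5 equiv), CH2Cl2, −78 °C → rt; H2O quench; crude acid then TsOH·H2O (cat.), PhMe, reflux (Dean–Stark)
Reagents that add atoms: none
Why: Lewis-acid ether cleavage with BBr3 removes all three aryl methyl groups, and the resulting ortho-hydroxy arylacetic acid should close to the five-membered lactone by acid-catalysed lactonisation; the ring is symmetric, so only one lactone can form.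

Step 2
Reactants: 3 4,6-dihydroxybenzofuran-2(3H)-one
Product: 4 4,6-bis(methoxymethoxy)benzofuran-2(3H)-one
Conditions: MOMCl (2.2 equiv), i-Pr2NEt (2.5 equiv), CH2Cl2, 0 °C → rt
Reagents that add atoms: chloromethyl methyl ether, COCCl
Why: Williamson-type O-alkylation of both phenols with the very reactive chloromethyl ether (MOM protection) under a hindered tertiary amine, which should neither open the aryl-ester lactone nor generate enough C3 enolate for C-alkylation.

Step 3
Reactants: 5 4-bromo-3-methoxyphenol
Product: 6 (4-bromo-3-methoxyphenoxy)triisopropylsilane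
Conditions: TIPSCl (1.1 equiv), imidazole (2 equiv), DMF, rt
Reagents that add atoms: chlorotriisopropylsilane, CC(C)[Si](Cl)(C(C)C)C(C)C
Why: Imidazole-promoted silylation of a phenol is routine, and the triisopropylsilyl aryl ether is chosen because it tolerates both mild base and methanolic acid.

Step 4
Reactants: 4 4,6-bis(methoxymethoxy)benzofuran-2(3H)-one; 6 (4-bromo-3-methoxyphenoxy)triisopropylsilane; 7 carbon monoxide
Product: 8 3-[2-methoxy-4-(triisopropylsilyloxy)benzoyl]-4,6-bis(methoxymethoxy)benzofuran-2(3H)-one (racemic; largely enolised)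
Conditions: Pd(dba)2 (5 mol %), Xantphos (5 mol %), MgCl2 (1.5 equiv), Et3N (3 equiv), CO (3 bar), MeCN–dioxane, 80 °C; aq. citric acid work-up
Reagents that add atoms: none
Why: Proposed new method: Pd(0)/Xantphos should insert into the C–Br bond of 6, CO insertion then gives an aroylpalladium(II) bromide, and the magnesium enolate of lactone 4 (soft enolisation by MgCl2/Et3N, the lactone C3–H being about as acidic as a malonate) replaces bromide and undergoes C-acyl reductive elimination, so that C1′–C(=O) and C(=O)–C3 are made in one operation. The closest known reaction type is the palladium-catalysed carbonylative α-arylation of ketones, 2-oxindoles and malonate-type pronucleophiles with aryl halides and CO, the lactone being the oxygen analogue of a 2-oxindole. No ring is closed, and the only new stereocentre (C3) is an enolisable 1,3-dicarbonyl carbon that is left racemic and disappears when the furan forms in step 5. Carbonylative coupling must beat direct α-arylation, which the large-bite-angle diphosphine and a few bar of CO should ensure by holding palladium in the acyl form, and C-acylation must beat O-acylation, which magnesium chelation favours, any enol ester being itself an aroyl donor that drains to the more stable chelated β-keto lactone enolate. Removal of the product as that unreactive enolate should also prevent a second acylation, and the amine base is too poor a nucleophile to open the lactone or to disturb the silyl and MOM ethers.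

Step 5
Reactants: 8 3-[2-methoxy-4-(triisopropylsilyloxy)benzoyl]-4,6-bis(methoxymethoxy)benzofuran-2(3H)-one
Product: 10 methyl 4,6-dihydroxy-2-[2-methoxy-4-(triisopropylsilyloxy)phenyl]benzofuran-3-carboxylate, via ring-opened methyl β-keto ester 9 (not isolated)
Conditions: HCl (1.25 M in MeOH), 0 °C → 45 °C
Reagents that add atoms: methanol, CO
Why: Acid-catalysed methanolysis opens the aryl-ester lactone to β-keto ester 9, whose freed ortho-phenol adds to the aryl ketone and dehydrates to the aromatic furan (cyclodehydration; the known acid isomerisation of 3-acylbenzofuran-2(3H)-ones to benzofuran-3-carboxylates), while the same medium transacetalises both MOM ethers and should leave the much more slowly solvolysed aryl triisopropylsilyl ether in place.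

Step 6
Reactants: 10 methyl 4,6-dihydroxy-2-[2-methoxy-4-(triisopropylsilyloxy)phenyl]benzofuran-3-carboxylate
Product: 11 methyl 4-hydroxy-6-methoxy-2-[2-methoxy-4-(triisopropylsilyloxy)phenyl]benzofuran-3-carboxylate
Conditions: MeI (1.05 equiv), K2CO3 (1.1 equiv), acetone, rt
Reagents that add atoms: iodomethane, CI
Why: Williamson etherification with one equivalent of base and electrophile should alkylate the exposed 6-OH, because the 4-OH is shielded by the neighbouring C3 ester and hydrogen-bonded to its carbonyl (the same bias that directs mono-alkylation of chelated dihydroxyaryl carbonyl compounds).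

Step 7
Reactants: 11 methyl 4-hydroxy-6-methoxy-2-[2-methoxy-4-(triisopropylsilyloxy)phenyl]benzofuran-3-carboxylate; 12 3-chloro-3-methylbut-1-yne
Product: 13 methyl 6-methoxy-2-[2-methoxy-4-(triisopropylsilyloxy)phenyl]-4-[(2-methylbut-3-yn-2-yl)oxy]benzofuran-3-carboxylate
Conditions: 12 (1.5 equiv), CuCl2·2H2O (1 mol %), DBU (1.6 equiv), MeCN, 0 °C → rt
Reagents that add atoms: none
Why: Copper-catalysed propargylic etherification (phenoxide capture of a copper acetylide/allenylidene at the tertiary carbon) is the standard entry to aryl 1,1-dimethylpropargyl ethers and is known to work on phenols hydrogen-bonded to an ortho carbonyl group.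

Step 8
Reactants: 13 methyl 6-methoxy-2-[2-methoxy-4-(triisopropylsilyloxy)phenyl]-4-[(2-methylbut-3-yn-2-yl)oxy]benzofuran-3-carboxylate
Product: 14 methyl 6-methoxy-2-[2-methoxy-4-(triisopropylsilyloxy)phenyl]-4-[(2-methylbut-3-en-2-yl)oxy]benzofuran-3-carboxylate
Conditions: H2 (1 atm), Lindlar catalyst, quinoline, EtOAc, rt
Reagents that add atoms: none
Why: Lindlar semi-hydrogenation stops a terminal alkyne at the alkene and leaves the benzofuran, ester and silyl ether untouched.

Step 9
Reactants: 14 methyl 6-methoxy-2-[2-methoxy-4-(triisopropylsilyloxy)phenyl]-4-[(2-methylbut-3-en-2-yl)oxy]benzofuran-3-carboxylate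
Product: 16 methyl 4-hydroxy-6-methoxy-2-[2-methoxy-4-(triisopropylsilyloxy)phenyl]-5-(3-methylbut-2-en-1-yl)benzofuran-3-carboxylate, via C5-prenyl dienone 15 (not isolated)
Conditions: PhNEt2, 130 °C
Reagents that add atoms: none
Why: Aromatic Claisen rearrangement: the [3,3] shift from O4 can only reach C5 (the other ortho position, C3a, is the ring fusion), the allyl inversion turns the 1,1-dimethylallyl ether into the linear prenyl group, and tautomerisation of dienone 15 restores the phenol; the basic solvent suppresses acid-induced ether cleavage.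

Step 10
Reactants: 16 methyl 4-hydroxy-6-methoxy-2-[2-methoxy-4-(triisopropylsilyloxy)phenyl]-5-(3-methylbut-2-en-1-yl)benzofuran-3-carboxylate
Product: 17 3-(hydroxymethyl)-6-methoxy-2-[2-methoxy-4-(triisopropylsilyloxy)phenyl]-5-(3-methylbut-2-en-1-yl)benzofuran-4-ol
Conditions: DIBAL-H (4 equiv), CH2Cl2, −78 → 0 °C; Rochelle salt work-up
Reagents that add atoms: none
Why: Hydride reduction of the ester to the primary alcohol with excess DIBAL-H (one equivalent is consumed by the phenol) should spare the prenyl alkene and the aryl silyl ether; the sensitive hydroxymethyl phenol is used at once.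

Step 11
Reactants: 17 3-(hydroxymethyl)-6-methoxy-2-[2-methoxy-4-(triisopropylsilyloxy)phenyl]-5-(3-methylbut-2-en-1-yl)benzofuran-4-ol
Product: 18 4-hydroxy-6-methoxy-2-[2-methoxy-4-(triisopropylsilyloxy)phenyl]-5-(3-methylbut-2-en-1-yl)benzofuran-3-carbaldehyde
Conditions: activated MnO2 (10 equiv), CH2Cl2, rt
Reagents that add atoms: none
Why: Activated MnO2 oxidises the benzylic-type benzofuran-3-ylmethanol selectively to the aldehyde without over-oxidation and without touching the prenyl group.

Step 12
Reactants: 18 4-hydroxy-6-methoxy-2-[2-methoxy-4-(triisopropylsilyloxy)phenyl]-5-(3-methylbut-2-en-1-yl)benzofuran-3-carbaldehyde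
Product: 19 4-hydroxy-2-(4-hydroxy-2-methoxyphenyl)-6-methoxy-5-(3-methylbut-2-en-1-yl)benzofuran-3-carbaldehyde (ebenfuran IV)
Conditions: TBAF (1.2 equiv), AcOH (1.2 equiv), THF, 0 °C
Reagents that add atoms: none
Why: Fluoride-induced desilylation cleaves the aryl silyl ether rapidly, and the acetic acid buffer keeps the aldehyde and the prenylated phenol away from strongly basic phenoxide conditions.

**Compound list**

1 | (2,4,6-trimethoxyphenyl)acetic acid | COc1cc(OC)c(CC(=O)O)c(OC)c1 | starting material
2 | (2,4,6-trihydroxyphenyl)acetic acid | Oc1cc(O)c(CC(=O)O)c(O)c1 | intermediate (not isolated)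
3 | 4,6-dihydroxybenzofuran-2(3H)-one | Oc1cc(O)c2c(c1)OC(=O)C2 | intermediate
4 | 4,6-bis(methoxymethoxy)benzofuran-2(3H)-one | COCOc1cc(OCOC)c2c(c1)OC(=O)C2 | intermediate
5 | 4-bromo-3-methoxyphenol | COc1cc(O)ccc1Br | starting material
6 | (4-bromo-3-methoxyphenoxy)triisopropylsilane | COc1cc(O[Si](C(C)C)(C(C)C)C(C)C)ccc1Br | intermediate
7 | carbon monoxide | [C-]#[O+] | starting material
8 | 3-[2-methoxy-4-(triisopropylsilyloxy)benzoyl]-4,6-bis(methoxymethoxy)benzofuran-2(3H)-one (racemic, enolisable) | COCOc1cc(OCOC)c2c(c1)OC(=O)C2C(=O)c1ccc(O[Si](C(C)C)(C(C)C)C(C)C)cc1OC | intermediate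
9 | methyl 2-[2-hydroxy-4,6-bis(methoxymethoxy)phenyl]-3-[2-methoxy-4-(triisopropylsilyloxy)phenyl]-3-oxopropanoate (racemic, enolisable) | COCOc1cc(O)c(C(C(=O)OC)C(=O)c2ccc(O[Si](C(C)C)(C(C)C)C(C)C)cc2OC)c(OCOC)c1 | intermediate (not isolated)
10 | methyl 4,6-dihydroxy-2-[2-methoxy-4-(triisopropylsilyloxy)phenyl]benzofuran-3-carboxylate | COC(=O)c1c(-c2ccc(O[Si](C(C)C)(C(C)C)C(C)C)cc2OC)oc2cc(O)cc(O)c12 | intermediate
11 | methyl 4-hydroxy-6-methoxy-2-[2-methoxy-4-(triisopropylsilyloxy)phenyl]benzofuran-3-carboxylate | COC(=O)c1c(-c2ccc(O[Si](C(C)C)(C(C)C)C(C)C)cc2OC)oc2cc(OC)cc(O)c12 | intermediate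
12 | 3-chloro-3-methylbut-1-yne | CC(C)(Cl)C#C | starting material
13 | methyl 6-methoxy-2-[2-methoxy-4-(triisopropylsilyloxy)phenyl]-4-[(2-methylbut-3-yn-2-yl)oxy]benzofuran-3-carboxylate | COC(=O)c1c(-c2ccc(O[Si](C(C)C)(C(C)C)C(C)C)cc2OC)oc2cc(OC)cc(OC(C)(C)C#C)c12 | intermediate
14 | methyl 6-methoxy-2-[2-methoxy-4-(triisopropylsilyloxy)phenyl]-4-[(2-methylbut-3-en-2-yl)oxy]benzofuran-3-carboxylate | COC(=O)c1c(-c2ccc(O[Si](C(C)C)(C(C)C)C(C)C)cc2OC)oc2cc(OC)cc(OC(C)(C)C=C)c12 | intermediate
15 | methyl 6-methoxy-2-[2-methoxy-4-(triisopropylsilyloxy)phenyl]-5-(3-methylbut-2-en-1-yl)-4-oxo-4,5-dihydrobenzofuran-3-carboxylate (racemic at C5) | COC(=O)C1=C(c2ccc(O[Si](C(C)C)(C(C)C)C(C)C)cc2OC)OC2=C1C(=O)C(CC=C(C)C)C(OC)=C2 | intermediate (not isolated)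
16 | methyl 4-hydroxy-6-methoxy-2-[2-methoxy-4-(triisopropylsilyloxy)phenyl]-5-(3-methylbut-2-en-1-yl)benzofuran-3-carboxylate | COC(=O)c1c(-c2ccc(O[Si](C(C)C)(C(C)C)C(C)C)cc2OC)oc2cc(OC)c(CC=C(C)C)c(O)c12 | intermediate
17 | 3-(hydroxymethyl)-6-methoxy-2-[2-methoxy-4-(triisopropylsilyloxy)phenyl]-5-(3-methylbut-2-en-1-yl)benzofuran-4-ol | OCc1c(-c2ccc(O[Si](C(C)C)(C(C)C)C(C)C)cc2OC)oc2cc(OC)c(CC=C(C)C)c(O)c12 | intermediate
18 | 4-hydroxy-6-methoxy-2-[2-methoxy-4-(triisopropylsilyloxy)phenyl]-5-(3-methylbut-2-en-1-yl)benzofuran-3-carbaldehyde | O=Cc1c(-c2ccc(O[Si](C(C)C)(C(C)C)C(C)C)cc2OC)oc2cc(OC)c(CC=C(C)C)c(O)c12 | intermediate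
19 | 4-hydroxy-2-(4-hydroxy-2-methoxyphenyl)-6-methoxy-5-(3-methylbut-2-en-1-yl)benzofuran-3-carbaldehyde (ebenfuran IV, achiral) | COc1cc(O)ccc1-c1oc2cc(OC)c(CC=C(C)C)c(O)c2c1C=O | target

**Step count**

Total steps: 12. Longest linear sequence: 11 steps (steps 1, 2 and 4–12, from 1 to 19); step 3 is the only side branch.

**Steps most likely to fail**

1. Step 4. The hindered lactone enolate (flanked by the 4-OMOM group) may capture the ortho-substituted aroylpalladium species too slowly, so that direct α-arylation, O-acylation or self-condensation and ring opening of the lactone take over. Fallback with known chemistry, setting out from bromide 6 and lactone 4 and returning at 8: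
   - Bromine–lithium exchange on 6 (n-BuLi, THF, −78 °C) followed by CO2 should give 2-methoxy-4-(triisopropylsilyloxy)benzoic acid F1.
   - Ghosez's reagent (1-chloro-N,N,2-trimethylprop-1-en-1-amine, CH2Cl2, rt), which is neutral and spares the silyl ether, converts it into 2-methoxy-4-(triisopropylsilyloxy)benzoyl chloride F2.
   - Lactone 4 is O-aroylated with F2 (Et3N, CH2Cl2, 0 °C) to the enol ester 4,6-bis(methoxymethoxy)benzofuran-2-yl 2-methoxy-4-(triisopropylsilyloxy)benzoate F3.
   - Added DMAP then effects the known Steglich-type O-to-C acyl migration of benzofuranone enol esters, giving 8, from which step 5 continues. The carbonyl carbon then comes from CO2 rather than CO, but the same two bonds to the future furan C2 are formed.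

2. Step 5. The aryl silyl ether may be slowly solvolysed, or the β-keto ester 9 may fragment by retro-Claisen cleavage, during the time the two acetals need for complete removal. Fallback, setting out from phenol 5 and lactone 4 and returning at 11, carries the ring-B oxygen as an acid-inert benzyl ether and exchanges it for silicon before any alkene is present:
   - Benzylation of 5 (BnBr, K2CO3, acetone) gives 4-(benzyloxy)-1-bromo-2-methoxybenzene F4.
   - F4 is coupled with 4 and 7 under the conditions of step 4 to give 3-[4-(benzyloxy)-2-methoxybenzoyl]-4,6-bis(methoxymethoxy)benzofuran-2(3H)-one F5.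
   - Methanolic HCl, now usable under forcing conditions, leads through the ring-opened methyl 3-[4-(benzyloxy)-2-methoxyphenyl]-2-[2-hydroxy-4,6-bis(methoxymethoxy)phenyl]-3-oxopropanoate F6 to methyl 2-[4-(benzyloxy)-2-methoxyphenyl]-4,6-dihydroxybenzofuran-3-carboxylate F7.
   - 6-O-Methylation as in step 6 gives methyl 2-[4-(benzyloxy)-2-methoxyphenyl]-4-hydroxy-6-methoxybenzofuran-3-carboxylate F8.
   - Hydrogenolysis (H2, Pd/C, EtOAc) gives methyl 4-hydroxy-2-(4-hydroxy-2-methoxyphenyl)-6-methoxybenzofuran-3-carboxylate F9.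
   - Silylation with TIPSCl/imidazole, selective for the unhindered 4′-OH over the ester-chelated 4-OH, gives 11.

3. Step 7. The hindered, hydrogen-bonded 4-phenoxide may fail to attack the tertiary carbon of the copper-bound propargyl electrophile, so that elimination of 12 to the enyne consumes the reagent. Fallback, setting out from 11 and returning at 16, avoids forming a tertiary ether:
   - O-Alkylation with the primary electrophile prenyl bromide (K2CO3, acetone, reflux) should give methyl 6-methoxy-2-[2-methoxy-4-(triisopropylsilyloxy)phenyl]-4-[(3-methylbut-2-en-1-yl)oxy]benzofuran-3-carboxylate F10.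
   - The known acidic-clay (montmorillonite K10, CH2Cl2, 0 °C → rt) [1,3]-shift of aryl prenyl ethers then moves the prenyl group to the only free ortho position, C5, giving 16. Steps 8 and 9 are skipped; the C7 (para) isomer would have to be separated if it forms.

**Further compounds**

F1 | step 4 | 2-methoxy-4-(triisopropylsilyloxy)benzoic acid | COc1cc(O[Si](C(C)C)(C(C)C)C(C)C)ccc1C(=O)O
F2 | step 4 | 2-methoxy-4-(triisopropylsilyloxy)benzoyl chloride | COc1cc(O[Si](C(C)C)(C(C)C)C(C)C)ccc1C(=O)Cl
F3 | step 4 | 4,6-bis(methoxymethoxy)benzofuran-2-yl 2-methoxy-4-(triisopropylsilyloxy)benzoate | COCOc1cc(OCOC)c2cc(OC(=O)c3ccc(O[Si](C(C)C)(C(C)C)C(C)C)cc3OC)oc2c1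
F4 | step 5 | 4-(benzyloxy)-1-bromo-2-methoxybenzene | COc1cc(OCc2ccccc2)ccc1Br
F5 | step 5 | 3-[4-(benzyloxy)-2-methoxybenzoyl]-4,6-bis(methoxymethoxy)benzofuran-2(3H)-one (racemic, enolisable) | COCOc1cc(OCOC)c2c(c1)OC(=O)C2C(=O)c1ccc(OCc2ccccc2)cc1OC
F6 | step 5 | methyl 3-[4-(benzyloxy)-2-methoxyphenyl]-2-[2-hydroxy-4,6-bis(methoxymethoxy)phenyl]-3-oxopropanoate (racemic, not isolated) | COCOc1cc(O)c(C(C(=O)OC)C(=O)c2ccc(OCc3ccccc3)cc2OC)c(OCOC)c1
F7 | step 5 | methyl 2-[4-(benzyloxy)-2-methoxyphenyl]-4,6-dihydroxybenzofuran-3-carboxylate | COC(=O)c1c(-c2ccc(OCc3ccccc3)cc2OC)oc2cc(O)cc(O)c12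
F8 | step 5 | methyl 2-[4-(benzyloxy)-2-methoxyphenyl]-4-hydroxy-6-methoxybenzofuran-3-carboxylate | COC(=O)c1c(-c2ccc(OCc3ccccc3)cc2OC)oc2cc(OC)cc(O)c12
F9 | step 5 | methyl 4-hydroxy-2-(4-hydroxy-2-methoxyphenyl)-6-methoxybenzofuran-3-carboxylate | COC(=O)c1c(-c2ccc(O)cc2OC)oc2cc(OC)cc(O)c12
F10 | step 7 | methyl 6-methoxy-2-[2-methoxy-4-(triisopropylsilyloxy)phenyl]-4-[(3-methylbut-2-en-1-yl)oxy]benzofuran-3-carboxylate | COC(=O)c1c(-c2ccc(O[Si](C(C)C)(C(C)C)C(C)C)cc2OC)oc2cc(OC)cc(OCC=C(C)C)c12
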